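## Plan

- Dienone ring numbering: C1 (C=O), C2 (bears the isoindolinone), C3 (OH), C4 (H), C5 (CH3), C6 (two prenyl groups).
- Cuts: C3 O–H goes back to O–Si. The dienone ring is then cut at C1–C2 and C3–C4, with C1–C6 broken and re-made on the way. This releases C2–C3 as a siloxyalkyne already bonded to C3 of the isoindolinone, and leaves C1, C4, C5, C6 as 3-methyl-4,4-diprenylcyclobut-2-enone. The lactam N–C(=O) bond and the C3–alkyne bond are cut last.
- Enabling feature: C6 is quaternary and sits between C1=O and the end of the C2=C3–C4=C5 diene. The ring is therefore the 6π valence isomer of the dienylketene O=C1=C2–C3=C4–C5=C6, which is the 4π-opened form of a 4-alkenylcyclobutenone. Oxygen on C3 and carbon on C2 are the polarity pattern of an oxygen-substituted alkyne.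
- Forward order: the benzene ring is bought. The lactam ring closes by aminolysis of the ortho ester (step 5). A four-membered ring is made by ketene/ethoxyacetylene [2+2] (step 10). It grows by two carbons to the dienone ring in step 12, which also joins the two fragments.
- Stereochemistry: the only stereocentre (isoindolinone C3, S) comes from (S)-tert-butanesulfinamide through an ethynyl Grignard addition (step 4). C6 carries two identical groups, so no other centre arises.

Key step: step 12

Assumption: C3–H next to the vinylogous acid is taken as configurationally stable under neutral or weakly acidic conditions up to 80 °C, so strong base and hot acid are avoided after step 6. The same spatial arrangement is called (R) in 6–11 and (S) in 24–27 only because ethynyl and silyloxyethynyl rank below the aryl carbon in the CIP order.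

## Route

Step 1
Reactants: 1 methyl 3-methoxy-2-methylbenzoate
Product: 2 methyl 2-(bromomethyl)-3-methoxybenzoate
Conditions: NBS (1.05 equiv), AIBN (cat.), PhCF3, reflux
Reagents that add atoms: N-bromosuccinimide O=C1CCC(=O)N1Br
Why: Wohl–Ziegler bromination, in which the radical chain attacks the only benzylic C–H bonds while the non-polar medium suppresses ionic ring bromination.

Step 2
Reactants: 2 methyl 2-(bromomethyl)-3-methoxybenzoate
Product: 3 methyl 2-formyl-3-methoxybenzoate
Conditions: N-methylmorpholine N-oxide (3 equiv), 4 Å sieves, MeCN, rt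
Reagents that add atoms: N-methylmorpholine N-oxide C[N+]1([O-])CCOCC1
Why: Kornblum-type oxidation of a benzylic bromide by an amine N-oxide (SN2 by oxygen, then loss of N-methylmorpholine), which stops at the aldehyde and runs cold enough to avoid phthalide formation.

Step 3
Reactants: 3 methyl 2-formyl-3-methoxybenzoate; 4 (S)-2-methylpropane-2-sulfinamide
Product: 5 methyl 2-[(E)-{[(S)-tert-butylsulfinyl]imino}methyl]-3-methoxybenzoate
Conditions: CuSO4 (2.5 equiv), PPTS (5 mol %), CH2Cl2, reflux
Reagents that add atoms: none
Why: Desiccant-driven condensation of an aldehyde with tert-butanesulfinamide, which should give only the E aldimine and leaves the sulfur stereocentre and the methyl ester untouched.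

Step 4
Reactants: 5 methyl 2-[(E)-{[(S)-tert-butylsulfinyl]imino}methyl]-3-methoxybenzoate
Product: 6 methyl 2-[(1R)-1-{[(S)-tert-butylsulfinyl]amino}prop-2-yn-1-yl]-3-methoxybenzoate
Conditions: HC≡CMgBr (0.5 M in THF, 2.5 equiv), CH2Cl2, −78 → −40 °C; then sat. aq NH4Cl
Reagents that add atoms: ethynylmagnesium bromide C#C[Mg]Br
Why: 1,2-Addition of an alkynyl Grignard reagent to an N-tert-butanesulfinyl aldimine through the six-membered magnesium-bridged chair favoured in a weakly coordinating solvent, in which the (S)-sulfinyl group with equatorial tert-butyl steers ethynyl to the Re face of C=N and sets the (R) centre, the minor diastereomer being removed by chromatography.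

Step 5
Reactants: 6 methyl 2-[(1R)-1-{[(S)-tert-butylsulfinyl]amino}prop-2-yn-1-yl]-3-methoxybenzoate
Product: 8 (3R)-3-ethynyl-4-methoxyisoindolin-1-one, via amino ester hydrochloride 7 (not isolated)
Conditions: HCl (4 M in dioxane), MeOH, 0 °C → rt; concentrate; Et3N, MeOH, 40 °C
Reagents that add atoms: none
Why: Acidic methanolysis of the S–N bond followed by 5-exo-trig lactamisation of the neutralised amine onto the ortho ester, with no bond to the stereocentre broken and a base too weak to remove C3–H.

Step 6
Reactants: 8 (3R)-3-ethynyl-4-methoxyisoindolin-1-one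
Product: 11 (3R)-4-methoxy-3-[(triisopropylsilyloxy)ethynyl]isoindolin-1-one, via dilithio acetylide 9 (not isolated), via dilithium ynolate 10 (not isolated)
Conditions: n-BuLi (2.1 equiv), THF, −78 °C; LiOOt-Bu (from t-BuOOH and LiHMDS, THF, −78 °C), −78 → 0 °C; TIPSOTf (1.2 equiv), −78 → 0 °C; then H2O
Reagents that add atoms: tert-butyl hydroperoxide (as its lithium salt, gives the oxygen atom) CC(C)(C)OO; triisopropylsilyl trifluoromethanesulfonate CC(C)[Si](C(C)C)(C(C)C)OS(=O)(=O)C(F)(F)F
Why: Oxenoid oxidation of a lithium acetylide with lithium tert-butyl peroxide to the ynolate and O-silylation with a bulky triflate, the standard route from terminal alkynes to siloxyalkynes, in which prior N-lithiation shields C3–H from deprotonation and the ynolate oxygen should outrun the hindered lactam nitrogen and LiOt-Bu for the silyl triflate.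

Step 7
Reactants: 12 dimethyl malonate; 13 prenyl bromide (1-bromo-3-methylbut-2-ene)
Product: 14 dimethyl 2,2-bis(3-methylbut-2-enyl)malonate
Conditions: NaH (2.3 equiv), 13 (2.3 equiv), THF/DMF, 0 °C → rt
Reagents that add atoms: none
Why: Double SN2 alkylation of the malonate enolate (malonic ester synthesis) at the primary terminus of the allylic bromide.

Step 8
Reactants: 14 dimethyl 2,2-bis(3-methylbut-2-enyl)malonate
Product: 16 5-methyl-2-(3-methylbut-2-enyl)hex-4-enoic acid (diprenylacetic acid), via diprenylmalonic acid 15 (not isolated)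
Conditions: KOH, MeOH/H2O, reflux; 2 M HCl, 0 °C; then neat, 160 °C
Reagents that add atoms: potassium hydroxide [K+].[OH-]
Why: Saponification and thermal decarboxylation of the geminal diacid through the cyclic six-membered transition state (malonic ester synthesis), to which the trisubstituted alkenes are inert.

Step 9
Reactants: 16 diprenylacetic acid
Product: 17 5-methyl-2-(3-methylbut-2-enyl)hex-4-enoyl chloride
Conditions: (COCl)2 (1.2 equiv), DMF (cat.), CH2Cl2, 0 °C → rt
Reagents that add atoms: oxalyl chloride O=C(Cl)C(=O)Cl
Why: Vilsmeier-type chlorination of a carboxylic acid, mild enough that the prenyl double bonds do not take up HCl.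

Step 10
Reactants: 17 5-methyl-2-(3-methylbut-2-enyl)hex-4-enoyl chloride; 18 ethoxyacetylene
Product: 20 3-ethoxy-4,4-bis(3-methylbut-2-enyl)cyclobut-2-en-1-one, via diprenylketene 19 (not isolated)
Conditions: Et3N (1.5 equiv), 18 (3 equiv, solution in hexanes), Et2O, rt → 35 °C
Reagents that add atoms: none
Why: Dehydrochlorination to the dialkylketene and regiospecific ketene–ynol ether [2+2] cycloaddition (carbonyl carbon to the nucleophilic CH terminus), the standard entry to 3-ethoxy-4,4-dialkylcyclobutenones, the one-carbon tether keeping the prenyl alkenes out of reach of the ketene.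

Step 11
Reactants: 20 3-ethoxy-4,4-bis(3-methylbut-2-enyl)cyclobut-2-en-1-one
Product: 22 3-methyl-4,4-bis(3-methylbut-2-enyl)cyclobut-2-en-1-one, via tertiary cyclobutenol 21 (not isolated)
Conditions: MeLi (1.2 equiv), Et2O, −78 °C; then 1 M HCl, 0 °C
Reagents that add atoms: methyllithium [Li]C; water O
Why: 1,2-Addition to the vinylogous ester carbonyl and acid-induced allylic transposition with loss of ethanol (Stork–Danheiser transposition), the standard route to 3-alkylcyclobutenones.

Step 12
Reactants: 11 (3R)-4-methoxy-3-[(triisopropylsilyloxy)ethynyl]isoindolin-1-one; 22 3-methyl-4,4-bis(3-methylbut-2-enyl)cyclobut-2-en-1-one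
Product: 26 (3S)-4-methoxy-3-[4-methyl-5,5-bis(3-methylbut-2-enyl)-6-oxo-2-(triisopropylsilyloxy)cyclohexa-1,3-dien-1-yl]isoindolin-1-one, via vinylketene 23 (not isolated), via 4-alkenylcyclobutenone 24 (not isolated), via dienylketene 25 (not isolated)
Conditions: 22 (2 equiv), PhMe (0.4 M in 11), degassed, hν (365 nm), 20 °C; then dark, 80 °C
Reagents that add atoms: none
Why: Proposed new method: light opens the four-membered ring of 22 (4π electrocyclic) to vinylketene 23, whose carbonyl carbon is attacked by the oxygen-polarised carbon of siloxyalkyne 11 in a [2+2] cycloaddition to give 24, and at 80 °C 24 opens reversibly (4π) to dienylketene 25, whose isomer with the alkenyl group cis to the ketene closes C1–C6 by 6π electrocyclisation, so that the two alkyne carbons end up inserted between C1 and C4 of the old four-membered ring (4 → 6). The closest known reaction type is the Danheiser benzannulation in its siloxyalkyne variant; what is new is the fully substituted vinyl terminus, which leaves C6 without hydrogen and halts the cascade at the 6,6-dialkylcyclohexa-2,4-dienone, a closure that is the thermal reverse of the Barton–Quinkert ring opening of such dienones and has a parallel in the Dötz-type cyclohexadienone annulation of β,β-disubstituted alkenyl chromium carbene complexes. Ring closures: the transient four-membered ring by ketene–alkyne [2+2] cycloaddition, the six-membered ring by disrotatory 6π electrocyclisation. No lasting stereocentre is made, since C4 of 24 (formed as both epimers) becomes sp2 again and C6 carries two identical prenyl groups, while C3 of the isoindolinone is a spectator under neutral aprotic conditions and keeps its configuration. The step needs regioselectivity, secured by the donor oxygen of 11 that places the isoindolinone at C2 and the silyloxy group at C3, and chemoselectivity of the ketenes for the alkyne over the lactam N–H and the prenyl alkenes, secured by the far higher ketenophilicity of a siloxyalkyne and by the very fast 6π closure of 25. Generating 23 with light at 20 °C rather than by heating a 4,4-dialkylcyclobutenone above 110 °C holds back its [1,5]-hydrogen shift and its intramolecular [2+2] reaction and spares 26 from [3,3] shifts of its prenyl groups.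

Step 13
Reactants: 26 (3S)-4-methoxy-3-[4-methyl-5,5-bis(3-methylbut-2-enyl)-6-oxo-2-(triisopropylsilyloxy)cyclohexa-1,3-dien-1-yl]isoindolin-1-one
Product: 27 (3S)-3-[2-hydroxy-4-methyl-5,5-bis(3-methylbut-2-enyl)-6-oxocyclohexa-1,3-dien-1-yl]-4-methoxyisoindolin-1-one (target)
Conditions: HF·pyridine, pyridine/THF, 0 °C
Reagents that add atoms: none
Why: Fluoride cleavage of a silyl vinylogous ester, very labile because a vinylogous carboxylate leaves, under buffered weakly acidic conditions that should neither start retro-Mannich racemisation at C3 nor cyclise the enol onto a prenyl group.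

## Compound list

1 | methyl 3-methoxy-2-methylbenzoate | COC(=O)c1cccc(OC)c1C | starting material
2 | methyl 2-(bromomethyl)-3-methoxybenzoate | COC(=O)c1cccc(OC)c1CBr | intermediate
3 | methyl 2-formyl-3-methoxybenzoate | COC(=O)c1cccc(OC)c1C=O | intermediate
4 | (S)-2-methylpropane-2-sulfinamide | CC(C)(C)[S@](=O)N | starting material
5 | methyl 2-[(E)-{[(S)-tert-butylsulfinyl]imino}methyl]-3-methoxybenzoate | CC(C)(C)[S@](=O)/N=C/c1c(OC)cccc1C(=O)OC | intermediate
6 | methyl 2-[(1R)-1-{[(S)-tert-butylsulfinyl]amino}prop-2-yn-1-yl]-3-methoxybenzoate | CC(C)(C)[S@](=O)N[C@H](C#C)c1c(OC)cccc1C(=O)OC | intermediate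
7 | methyl 2-[(1R)-1-aminoprop-2-yn-1-yl]-3-methoxybenzoate hydrochloride | Cl.N[C@H](C#C)c1c(OC)cccc1C(=O)OC | intermediate
8 | (3R)-3-ethynyl-4-methoxyisoindolin-1-one | COc1cccc2c1[C@@H](C#C)NC2=O | intermediate
9 | N,C-dilithio derivative of 8 (lactam nitrogen and alkyne terminus) | [Li+].[Li+].COc1cccc2c1[C@@H](C#[C-])[N-]C2=O | intermediate
10 | dilithium ynolate/lactamate derived from 9 | [Li+].[Li+].COc1cccc2c1[C@@H](C#C[O-])[N-]C2=O | intermediate
11 | (3R)-4-methoxy-3-[(triisopropylsilyloxy)ethynyl]isoindolin-1-one | COc1cccc2c1[C@@H](C#CO[Si](C(C)C)(C(C)C)C(C)C)NC2=O | intermediate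
12 | dimethyl malonate | COC(=O)CC(=O)OC | starting material
13 | prenyl bromide | CC(C)=CCBr | starting material
14 | dimethyl 2,2-bis(3-methylbut-2-enyl)malonate | COC(=O)C(CC=C(C)C)(CC=C(C)C)C(=O)OC | intermediate
15 | 2,2-bis(3-methylbut-2-enyl)malonic acid | OC(=O)C(CC=C(C)C)(CC=C(C)C)C(=O)O | intermediate
16 | 5-methyl-2-(3-methylbut-2-enyl)hex-4-enoic acid | CC(C)=CCC(CC=C(C)C)C(=O)O | intermediate
17 | 5-methyl-2-(3-methylbut-2-enyl)hex-4-enoyl chloride | CC(C)=CCC(CC=C(C)C)C(=O)Cl | intermediate
18 | ethoxyacetylene | CCOC#C | starting material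
19 | bis(3-methylbut-2-enyl)ketene | CC(C)=CCC(=C=O)CC=C(C)C | intermediate
20 | 3-ethoxy-4,4-bis(3-methylbut-2-enyl)cyclobut-2-en-1-one | CCOC1=CC(=O)C1(CC=C(C)C)CC=C(C)C | intermediate
21 | 3-ethoxy-1-methyl-4,4-bis(3-methylbut-2-enyl)cyclobut-2-en-1-ol (racemic) | CCOC1=CC(C)(O)C1(CC=C(C)C)CC=C(C)C | intermediate
22 | 3-methyl-4,4-bis(3-methylbut-2-enyl)cyclobut-2-en-1-one | CC1=CC(=O)C1(CC=C(C)C)CC=C(C)C | intermediate
23 | 3,7-dimethyl-4-(3-methylbut-2-enyl)octa-1,3,6-trien-1-one (vinylketene) | O=C=CC(C)=C(CC=C(C)C)CC=C(C)C | intermediate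
24 | (3S)-4-methoxy-3-[3-(1-methyl-2,2-diprenylvinyl)-4-oxo-2-(triisopropylsilyloxy)cyclobut-1-en-1-yl]isoindolin-1-one, both epimers at the ring CH | COc1cccc2c1[C@@H](C1=C(O[Si](C(C)C)(C(C)C)C(C)C)C(C(C)=C(CC=C(C)C)CC=C(C)C)C1=O)NC2=O | intermediate
25 | dienylketene O=C=C(isoindolinonyl)–C(OTIPS)=CH–C(CH3)=C(prenyl)2, ketene carbon and alkenyl group cis on the C3=C4 bond, (3S) | COc1cccc2c1[C@@H](C(=C=O)/C(O[Si](C(C)C)(C(C)C)C(C)C)=C\C(C)=C(CC=C(C)C)CC=C(C)C)NC2=O | intermediate
26 | (3S)-4-methoxy-3-[4-methyl-5,5-bis(3-methylbut-2-enyl)-6-oxo-2-(triisopropylsilyloxy)cyclohexa-1,3-dien-1-yl]isoindolin-1-one | COc1cccc2c1[C@@H](C1=C(O[Si](C(C)C)(C(C)C)C(C)C)C=C(C)C(CC=C(C)C)(CC=C(C)C)C1=O)NC2=O | intermediate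
27 | (3S)-3-[2-hydroxy-4-methyl-5,5-bis(3-methylbut-2-enyl)-6-oxocyclohexa-1,3-dien-1-yl]-4-methoxyisoindolin-1-one | COc1cccc2c1[C@@H](C1=C(O)C=C(C)C(CC=C(C)C)(CC=C(C)C)C1=O)NC2=O | target

## Step count and risks

Total steps: 13. Longest linear sequence: 8 (steps 1–6, 12, 13). The second branch (steps 7–11) joins at step 12.

**Step 12 (labelled step).** Several processes may go wrong.
- The vinylketene may be lost by intramolecular [2+2] reaction with its cis prenyl group, or by [1,5]-hydrogen shift, before the alkyne captures it.
- Inward rotation of the bulky alkenyl group in the second ring opening may be too slow.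
- The product may drift by [3,3] shifts on heating.

The fallback uses known chemistry, sets out from 11 and comes back at 26. The cascade is run in its classical aromatising form, and the quaternary carbon is made afterwards by alkylative dearomatisation.
- Acetyl chloride, Et3N and 18 give 3-ethoxycyclobut-2-enone F1.
- MeLi followed by dilute HCl gives 3-methylcyclobut-2-enone F2.
- F2 and 11 in toluene at 80 °C undergo the Danheiser benzannulation to (3S)-3-[2-hydroxy-4-methyl-6-(triisopropylsilyloxy)phenyl]-4-methoxyisoindolin-1-one F3.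
- The sodium phenoxide of F3 (NaH, 1 equiv, toluene) is C-prenylated with 13 at the free ortho carbon. This gives (3S)-3-[2-hydroxy-4-methyl-3-(3-methylbut-2-enyl)-6-(triisopropylsilyloxy)phenyl]-4-methoxyisoindolin-1-one F4.
- The same treatment of F4 alkylates the now substituted ortho carbon with loss of aromaticity and gives 26.

**Step 6.** Competing deprotonation at C3 may erode the configuration. Silylation may occur at the lactam nitrogen. The ynolate may be lost by protonation.

The fallback sets out from 22, 18 and 3 and comes back at 27. The ring is expanded first on a simple alkyne, and the isoindolinone is attached afterwards.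
- 22 and 18 under the conditions of step 12 (sealed tube) give 3-ethoxy-5-methyl-6,6-bis(3-methylbut-2-enyl)cyclohexa-2,4-dien-1-one F5.
- LiOH in aqueous THF hydrolyses the vinylogous ester to 3-hydroxy-5-methyl-6,6-bis(3-methylbut-2-enyl)cyclohexa-2,4-dien-1-one F6.
- 3 and NH3 in MeOH give racemic 3-hydroxy-4-methoxyisoindolin-1-one F7.
- F6 and F7 are joined at C2 by a chiral phosphoric acid-catalysed amidoalkylation, a Mannich-type addition of the enol to the N-acylimine formed by loss of water (TRIP, toluene, 4 Å sieves, 0 °C). The catalyst antipode that delivers the (S) centre is used.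

**Step 4.** Facial selectivity may be poor, because the ortho ester and methoxy groups can bind magnesium and divert the addition from the sulfinyl-bridged chair.

The fallback sets out from 3 and comes back at 8. The stereocentre is set by a catalyst instead of an auxiliary.
- 3, p-anisidine and trimethylsilylacetylene with Cu(MeCN)4PF6 and a diphenyl-substituted pybox ligand undergo the enantioselective alkynylation/lactamisation cascade. This gives (3S)-4-methoxy-2-(4-methoxyphenyl)-3-[(trimethylsilyl)ethynyl]isoindolin-1-one F8.
- (NH4)2Ce(NO3)6 in aqueous MeCN at 0 °C removes the N-aryl group to give (3S)-4-methoxy-3-[(trimethylsilyl)ethynyl]isoindolin-1-one F9.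
- K2CO3 in MeOH removes the silyl group and gives 8.

## Further compounds

F1 | step 12 | 3-ethoxycyclobut-2-en-1-one | CCOC1=CC(=O)C1
F2 | step 12 | 3-methylcyclobut-2-en-1-one | CC1=CC(=O)C1
F3 | step 12 | (3S)-3-[2-hydroxy-4-methyl-6-(triisopropylsilyloxy)phenyl]-4-methoxyisoindolin-1-one | COc1cccc2c1[C@@H](c1c(O)cc(C)cc1O[Si](C(C)C)(C(C)C)C(C)C)NC2=O
F4 | step 12 | (3S)-3-[2-hydroxy-4-methyl-3-(3-methylbut-2-enyl)-6-(triisopropylsilyloxy)phenyl]-4-methoxyisoindolin-1-one | COc1cccc2c1[C@@H](c1c(O)c(CC=C(C)C)c(C)cc1O[Si](C(C)C)(C(C)C)C(C)C)NC2=O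
F5 | step 6 | 3-ethoxy-5-methyl-6,6-bis(3-methylbut-2-enyl)cyclohexa-2,4-dien-1-one | CCOC1=CC(=O)C(CC=C(C)C)(CC=C(C)C)C(C)=C1
F6 | step 6 | 3-hydroxy-5-methyl-6,6-bis(3-methylbut-2-enyl)cyclohexa-2,4-dien-1-one | OC1=CC(=O)C(CC=C(C)C)(CC=C(C)C)C(C)=C1
F7 | step 6 | 3-hydroxy-4-methoxyisoindolin-1-one (racemic) | COc1cccc2c1C(O)NC2=O
F8 | step 4 | (3S)-4-methoxy-2-(4-methoxyphenyl)-3-[(trimethylsilyl)ethynyl]isoindolin-1-one | COc1cccc2c1[C@@H](C#C[Si](C)(C)C)N(c1ccc(OC)cc1)C2=O
F9 | step 4 | (3S)-4-methoxy-3-[(trimethylsilyl)ethynyl]isoindolin-1-one | COc1cccc2c1[C@@H](C#C[Si](C)(C)C)NC2=O
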